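(Readings and results come from a simulation on assumed constants; the scatter is artificial.)

The pitfall is to lay the two runs side by side in percent, because a percent of the 0.15 M charge in the north run is more substance than a percent of the 0.10 M charge in the south-west run.

| setting | south-west | north | flask |
|---|---|---|---|
| solid substrate | 0.10 M | 0.15 M | 0.10 M |
| remark | the very flask that is asked about, followed so far | run made earlier |  |
| time |  |  | 4.0 min |

south-west run (percent of the solid substrate charged)

| time / s | target / % | starting material / % |
|---|---|---|
| 10.0 | 0 | 1.6 |
| 20.0 | 0 | 3.6 |

north run (percent of the solid substrate charged)

| time / min | target / % | starting material / % |
|---|---|---|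
| 0.333 | 1.4 | 2.3 |
| 0.667 | 0.2 | 5.5 |
| 1.50 | 0.1 | 13.1 |
| 4.00 | 0 | 19.8 |

(each reading ± 1 percentage point)

- solid, in amounts per volume of the solution: solid substrate
- at the start none of the solid substrate is in solution
- what has only dissolved of solid substrate counts as not reacted
- starting material means what is dissolved; the solid is not counted in it
- the reaction counts as stopped when no species that holds the solid substrate changes by six tenths of a point or more over the second half of the time

1. the state of affairs at 4.0 min: stopped, and by what, or still going (for what has run out or reacted, a solid counts together with what of it has only dissolved) (it is still moving / forward and back rates have come level / all of the solid substrate has reacted)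
2. target at 4.0 min, in percent of the solid substrate charged
3. starting material at 4.0 min, in percent of the solid substrate charged
4. isomer of the product at 4.0 min, in percent of the solid substrate charged

So we first ask how fast the solid substrate feeds the solution, in concentration. The north run reads 13.1% at 1.50 min, a rise in c(starting material) of 0.0131 M min⁻¹. The south-west run, with 3.6% at 20.0 s, gives 0.0108 M min⁻¹, which agrees within a scatter of 1 percentage point. We take this as a zero-order feed, a first reckoning. Charge over feed is 7.63 min for the south-west flask; we call this the feed time.

Does the solid last? The asked 4.0 min is 52.4% of the feed time, so we expect solid to remain and the south-west flask to be still moving.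

Where does the feed go? At that feed we reckon 34.9% of the north charge taken up by 4.00 min, yet the north run reads 19.8% of starting material and 0% of target. The feed slowed, or material went on into something unread, or both. With equal feed, we expect the south-west flask to reach the same c(starting material), 0.0297 M. That is 29.7% of its charge, with target near zero and, if the feed held, about 23 points beyond starting material, unread.

The forecast says it is still moving, with target 0%, starting material 24%, below our figure, and isomer of the product 0%, though “a loss channel could hide some”.

The south-west flask at 4.0 min: it is still moving, with target 2.72%, starting material 27.8% and isomer of the product 8.45%.

    starting material → intermediate (k = 0.00440 s⁻¹)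
    intermediate ⇌ target (K = 0.410, k = 0.0190 s⁻¹)
    intermediate ⇌ isomer of the product (K = 32.0, k = 0.0110 s⁻¹)
    solid substrate ⇌ starting material, rate k4*(cs4 - [starting material]) while solid is left; crystals form when [starting material] > cs4 (solubility = 0.0980 M, k = 0.00240 s⁻¹)

Part of what went unread in the south-west flask is the intermediate, 7.34% at 4.00 min. The feed time reckons 52.4% of the charge off the solid by 4.0 min, and the south-west flask shows 46.3% gone from it. For the same flask read at 2.5 min, the feed time gives 32.8%, and 30.6% has left the solid.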